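**Retrosynthetic overview**
- Target ⇐ Luche reduction of an (E)-enal, itself made by E-selective cross-metathesis of a bicyclic 2-substituted acrolein with an (R)-5-allyl-4-(hydroxymethyl)butenolide.
- Bicyclic acrolein ⇐ α-methylenation of a C4 aldehyde chain on the Δ8-drimene core ⇐ reductive removal of a C11 sulfone.
- Key step: ring B is closed by a radical C9–C10 bond formation. An H-atom-transfer-generated tertiary C10 radical on a preformed, enantioenriched ring A adds to the central carbon of an allenyl sulfone, giving the quaternary C10, the trans ring fusion and the tetrasubstituted C8=C9 alkene together.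
- Allenyl sulfone ⇐ (S)-γ-dihydroionone + an alkyne acetal (acetylide addition, sulfinate [2,3] shift); ring A comes from 3-methylcyclohexenone, with C5 set by Cu-catalysed asymmetric SN2' alkylation.
- Ring order: ring A (purchased), ring B (radical step); the butenolide ring is built separately from (R)-hex-5-en-1-yn-3-ol by carbomagnesiation/CO2.

Assumption: in steps 4 and 9 the ligand antipode is the one that gives the configuration drawn (to be confirmed by a test run). Compounds 6, 10 and 19 are taken as catalogue items, being the ketal-, acetal- and silyl-protected forms of 4-bromobutan-2-one, pent-4-ynal and propynal.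

**Route**

Step 1
Reactants: 1 3-methylcyclohex-2-en-1-one
Product: 3 3,3-dimethylcyclohex-1-en-1-yl trifluoromethanesulfonate, via bromomagnesium enolate 2 (not isolated)
Conditions: MeMgBr (1.2 equiv), CuBr·SMe2 (5 mol%), THF, −40 to 0 °C; then PhNTf2, DMPU, 0 °C to rt
Reagents that add atoms: methylmagnesium bromide C[Mg]Br; N-phenylbis(trifluoromethanesulfonimide) O=S(=O)(N(c1ccccc1)S(=O)(=O)C(F)(F)F)C(F)(F)F
Why: Cu-catalysed conjugate addition of the Grignard reagent builds the gem-dimethyl carbon and gives a regiodefined enolate, whose O-triflation fixes the double bond between the future C10 and C5; no stereocentre is formed.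

Step 2
Reactants: 3 3,3-dimethylcyclohex-1-en-1-yl trifluoromethanesulfonate
Product: 4 (3,3-dimethylcyclohex-1-en-1-yl)methanol
Conditions: Bu3SnCH2OH, Pd(PPh3)4 (5 mol%), LiCl, 1,4-dioxane, 95 °C
Reagents that add atoms: (tributylstannyl)methanol OC[Sn](CCCC)(CCCC)CCCC
Why: Stille cross-coupling of the vinyl triflate with the hydroxymethyl stannane gives the primary allylic alcohol with the alkene held in place.

Step 3
Reactants: 4 (3,3-dimethylcyclohex-1-en-1-yl)methanol
Product: 5 1-(chloromethyl)-3,3-dimethylcyclohex-1-ene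
Conditions: NCS, Me2S, CH2Cl2, −20 to 0 °C
Reagents that add atoms: N-chlorosuccinimide O=C1CCC(=O)N1Cl
Why: Corey–Kim chlorination, in which chloride displaces the alkoxysulfonium at the primary allylic carbon by SN2 without allylic shift.

Step 4
Reactants: 5 1-(chloromethyl)-3,3-dimethylcyclohex-1-ene; 6 2-(2-bromoethyl)-2-methyl-1,3-dioxolane
Product: 9 4-[(1S)-2,2-dimethyl-6-methylidenecyclohexyl]butan-2-one, via Grignard reagent 7 (not isolated), via ketal 8 (not isolated)
Conditions: Mg, THF, 25 °C (6 to 7); 5, CuTC (3 mol%), chiral phosphoramidite (3.3 mol%), CH2Cl2, −78 °C, slow addition of 7; then 1 M HCl, THF, rt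
Reagents that add atoms: water O
Why: Cu-catalysed asymmetric allylic alkylation (anti-SN2') delivers the alkyl group to the ring carbon next to the gem-dimethyl group, creating the exocyclic methylene and setting C5 as (S) under ligand control, and the acidic work-up hydrolyses the ketal.

Step 5
Reactants: 9 4-[(1S)-2,2-dimethyl-6-methylidenecyclohexyl]butan-2-one; 10 5,5-diethoxypent-1-yne
Product: 14 {[8-[(1S)-2,2-dimethyl-6-methylidenecyclohexyl]-1,1-diethoxy-6-methylocta-4,5-dien-4-yl]sulfonyl}benzene, via lithium acetylide 11 (not isolated), via lithium alkoxide 12 (not isolated), via propargyl sulfinate 13 (not isolated)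
Conditions: 10, n-BuLi, THF, −78 °C; 9, −78 to 0 °C; PhS(O)Cl, −78 °C to rt
Reagents that add atoms: benzenesulfinyl chloride O=S(Cl)c1ccccc1
Why: Acetylide 1,2-addition to the methyl ketone, O-sulfinylation of the tertiary alkoxide and the spontaneous [2,3]-sigmatropic propargyl sulfinate to allenyl sulfone rearrangement give the allene; the carbinol and axis configurations are irrelevant because both are destroyed in step 6.

Step 6
Reactants: 14 {[8-[(1S)-2,2-dimethyl-6-methylidenecyclohexyl]-1,1-diethoxy-6-methylocta-4,5-dien-4-yl]sulfonyl}benzene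
Product: 15 {[4,4-diethoxy-1-[(4aS,8aS)-2,5,5,8a-tetramethyl-3,4,4a,5,6,7,8,8a-octahydronaphthalen-1-yl]butyl]sulfonyl}benzene
Conditions: Fe(acac)3 (30 mol%), PhSiH3 (2.5 equiv), EtOH (0.02 M), 60 °C
Reagents that add atoms: none
Why: Proposed new method: an iron hydride transfers H• to the electron-rich 1,1-disubstituted alkene (Mukaiyama-type MHAT) to give the tertiary C10 radical, which adds 6-endo to the electrophilic central carbon of the allenyl sulfone (polarity-matched, closest known types being the Fe(acac)3/PhSiH3 MHAT–Giese cyclisation and the central-carbon cyclisation of δ-allenyl radicals); the new C9–C10 bond forms equatorially so the C10 methyl is axial and the decalin trans (C5 controls C10, as in stepwise radical polyene cyclisations), and the α-sulfonyl allyl radical is reduced and protonated next to sulfur, leaving the tetrasubstituted C8=C9 alkene.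

Step 7
Reactants: 15 {[4,4-diethoxy-1-[(4aS,8aS)-2,5,5,8a-tetramethyl-3,4,4a,5,6,7,8,8a-octahydronaphthalen-1-yl]butyl]sulfonyl}benzene
Product: 16 (4aS,8aS)-5-(4,4-diethoxybutyl)-1,1,4a,6-tetramethyl-1,2,3,4,4a,7,8,8a-octahydronaphthalene
Conditions: 6% Na(Hg), Na2HPO4, MeOH/THF, −20 °C
Reagents that add atoms: none
Why: Reductive desulfonylation (Julia-type) gives an allyl anion that is protonated at its less substituted terminus (C11), keeping the more stable tetrasubstituted alkene; the acetal survives the buffered medium.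

Step 8
Reactants: 16 (4aS,8aS)-5-(4,4-diethoxybutyl)-1,1,4a,6-tetramethyl-1,2,3,4,4a,7,8,8a-octahydronaphthalene
Product: 18 2-methylidene-4-[(4aS,8aS)-2,5,5,8a-tetramethyl-3,4,4a,5,6,7,8,8a-octahydronaphthalen-1-yl]butanal, via aldehyde 17 (not isolated)
Conditions: TsOH·H2O (5 mol%), acetone/H2O, rt; then 37% aq. CH2O, pyrrolidine (20 mol%), EtCO2H (20 mol%), i-PrOH, 45 °C
Reagents that add atoms: water O; formaldehyde C=O
Why: Acetal hydrolysis followed in the same pot by amine-catalysed α-methylenation (Mannich condensation–elimination) gives the 2-substituted acrolein needed for the metathesis.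

Step 9
Reactants: 19 3-(trimethylsilyl)prop-2-ynal
Product: 21 (3R)-hex-5-en-1-yn-3-ol, via silylated alkynol 20 (not isolated)
Conditions: allylSnBu3, (R)-BINOL (20 mol%), Ti(Oi-Pr)4 (10 mol%), 4 Å MS, CH2Cl2, −20 °C; then K2CO3 (cat.), MeOH, rt
Reagents that add atoms: allyltributylstannane C=CC[Sn](CCCC)(CCCC)CCCC
Why: Keck asymmetric allylation sets the carbinol (the future butenolide C5) as (R) by catalyst-controlled facial selection, and methanolysis removes the stannyl and alkynyl silyl groups.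

Step 10
Reactants: 21 (3R)-hex-5-en-1-yn-3-ol
Product: 24 (5R)-4-{[dimethyl(propan-2-yloxy)silyl]methyl}-5-(prop-2-en-1-yl)furan-2(5H)-one, via oxamagnesacycle 22 (not isolated), via hydroxy acid 23 (not isolated)
Conditions: (i-PrO)Me2SiCH2MgCl (3 equiv), CuI (10 mol%), THF, 0 °C to rt; CO2, −20 °C to rt; 1 M HCl
Reagents that add atoms: {[dimethyl(propan-2-yloxy)silyl]methyl}magnesium chloride CC(C)O[Si](C)(C)C[Mg]Cl; carbon dioxide O=C=O
Why: Cu-catalysed anti-carbomagnesiation of the propargylic alkoxide (Duboudin–Jousseaume type) puts the silylmethyl group on the carbinol-side alkyne carbon and magnesium cis to oxygen, so carboxylation and acidification close the butenolide; the carbinol stereocentre is untouched.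

Step 11
Reactants: 24 (5R)-4-{[dimethyl(propan-2-yloxy)silyl]methyl}-5-(prop-2-en-1-yl)furan-2(5H)-one
Product: 25 (5R)-4-(hydroxymethyl)-5-(prop-2-en-1-yl)furan-2(5H)-one
Conditions: 30% H2O2, KHCO3, THF/MeOH, rt
Reagents that add atoms: hydrogen peroxide OO
Why: Tamao–Fleming oxidation converts the alkoxysilyl C–Si bond into C–OH with only bicarbonate as base, which does not epimerise the γ-centre.

Step 12
Reactants: 18 2-methylidene-4-[(4aS,8aS)-2,5,5,8a-tetramethyl-3,4,4a,5,6,7,8,8a-octahydronaphthalen-1-yl]butanal; 25 (5R)-4-(hydroxymethyl)-5-(prop-2-en-1-yl)furan-2(5H)-one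
Product: 26 (2E)-4-[(2R)-3-(hydroxymethyl)-5-oxo-2,5-dihydrofuran-2-yl]-2-{2-[(4aS,8aS)-2,5,5,8a-tetramethyl-3,4,4a,5,6,7,8,8a-octahydronaphthalen-1-yl]ethyl}but-2-enal
Conditions: Hoveyda–Grubbs II (7 mol%), 25 (2.5 equiv), CH2Cl2, 40 °C
Reagents that add atoms: none
Why: Olefin cross-metathesis of a terminal alkene with a 2-substituted acrolein gives the trisubstituted enal with CHO trans to the new chain (thermodynamic E), which is the geometry the target needs; the tetrasubstituted and butenolide alkenes are inert.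

Step 13
Reactants: 26 (2E)-4-[(2R)-3-(hydroxymethyl)-5-oxo-2,5-dihydrofuran-2-yl]-2-{2-[(4aS,8aS)-2,5,5,8a-tetramethyl-3,4,4a,5,6,7,8,8a-octahydronaphthalen-1-yl]ethyl}but-2-enal
Product: 27 (5R)-4-(hydroxymethyl)-5-{(2E)-3-(hydroxymethyl)-5-[(4aS,8aS)-2,5,5,8a-tetramethyl-3,4,4a,5,6,7,8,8a-octahydronaphthalen-1-yl]pent-2-en-1-yl}furan-2(5H)-one
Conditions: NaBH4, CeCl3·7H2O, MeOH, −78 °C
Reagents that add atoms: none
Why: Luche reduction takes the enal to the allylic alcohol by 1,2-addition at low temperature, far faster than any attack on the butenolide, with no change in alkene geometry or stereocentres.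

**Compound list**

1 | 3-methylcyclohex-2-en-1-one | CC1=CC(=O)CCC1 | starting material
2 | bromomagnesium 3,3-dimethylcyclohex-1-en-1-olate | CC1(C)CCCC(O[Mg]Br)=C1 | intermediate
3 | 3,3-dimethylcyclohex-1-en-1-yl trifluoromethanesulfonate | CC1(C)CCCC(OS(=O)(=O)C(F)(F)F)=C1 | intermediate
4 | (3,3-dimethylcyclohex-1-en-1-yl)methanol | CC1(C)CCCC(CO)=C1 | intermediate
5 | 1-(chloromethyl)-3,3-dimethylcyclohex-1-ene | CC1(C)CCCC(CCl)=C1 | intermediate
6 | 2-(2-bromoethyl)-2-methyl-1,3-dioxolane (ketal-protected 4-bromobutan-2-one) | CC1(CCBr)OCCO1 | starting material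
7 | [2-(2-methyl-1,3-dioxolan-2-yl)ethyl]magnesium bromide | CC1(CC[Mg]Br)OCCO1 | intermediate
8 | 2-{2-[(1S)-2,2-dimethyl-6-methylidenecyclohexyl]ethyl}-2-methyl-1,3-dioxolane | C=C1CCCC(C)(C)[C@@H]1CCC1(C)OCCO1 | intermediate
9 | 4-[(1S)-2,2-dimethyl-6-methylidenecyclohexyl]butan-2-one ((S)-γ-dihydroionone) | C=C1CCCC(C)(C)[C@@H]1CCC(C)=O | intermediate
10 | 5,5-diethoxypent-1-yne (acetal-protected pent-4-ynal) | C#CCCC(OCC)OCC | starting material
11 | (5,5-diethoxypent-1-yn-1-yl)lithium | [Li]C#CCCC(OCC)OCC | intermediate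
12 | lithium 1-[(1S)-2,2-dimethyl-6-methylidenecyclohexyl]-8,8-diethoxy-3-methyloct-4-yn-3-olate (C3 epimers) | C=C1CCCC(C)(C)[C@@H]1CCC(C)(O[Li])C#CCCC(OCC)OCC | intermediate
13 | 1-[(1S)-2,2-dimethyl-6-methylidenecyclohexyl]-8,8-diethoxy-3-methyloct-4-yn-3-yl benzenesulfinate | C=C1CCCC(C)(C)[C@@H]1CCC(C)(OS(=O)c1ccccc1)C#CCCC(OCC)OCC | intermediate
14 | {[8-[(1S)-2,2-dimethyl-6-methylidenecyclohexyl]-1,1-diethoxy-6-methylocta-4,5-dien-4-yl]sulfonyl}benzene (allene axis unassigned) | C=C1CCCC(C)(C)[C@@H]1CCC(C)=C=C(CCC(OCC)OCC)S(=O)(=O)c1ccccc1 | intermediate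
15 | {[4,4-diethoxy-1-[(4aS,8aS)-2,5,5,8a-tetramethyl-3,4,4a,5,6,7,8,8a-octahydronaphthalen-1-yl]butyl]sulfonyl}benzene (epimers at the sulfonyl carbon) | CC1=C(C(CCC(OCC)OCC)S(=O)(=O)c2ccccc2)[C@@]2(C)CCCC(C)(C)[C@@H]2CC1 | intermediate
16 | (4aS,8aS)-5-(4,4-diethoxybutyl)-1,1,4a,6-tetramethyl-1,2,3,4,4a,7,8,8a-octahydronaphthalene | CC1=C(CCCC(OCC)OCC)[C@@]2(C)CCCC(C)(C)[C@@H]2CC1 | intermediate
17 | 4-[(4aS,8aS)-2,5,5,8a-tetramethyl-3,4,4a,5,6,7,8,8a-octahydronaphthalen-1-yl]butanal | CC1=C(CCCC=O)[C@@]2(C)CCCC(C)(C)[C@@H]2CC1 | intermediate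
18 | 2-methylidene-4-[(4aS,8aS)-2,5,5,8a-tetramethyl-3,4,4a,5,6,7,8,8a-octahydronaphthalen-1-yl]butanal | CC1=C(CCC(=C)C=O)[C@@]2(C)CCCC(C)(C)[C@@H]2CC1 | intermediate
19 | 3-(trimethylsilyl)prop-2-ynal | C[Si](C)(C)C#CC=O | starting material
20 | (3R)-1-(trimethylsilyl)hex-5-en-1-yn-3-ol | C=CC[C@@H](O)C#C[Si](C)(C)C | intermediate
21 | (3R)-hex-5-en-1-yn-3-ol | C=CC[C@@H](O)C#C | intermediate
22 | (5R)-4-{[dimethyl(propan-2-yloxy)silyl]methyl}-5-(prop-2-en-1-yl)-2,5-dihydro-1,2-oxamagnesole | C=CC[C@H]1O[Mg]C=C1C[Si](C)(C)OC(C)C | intermediate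
23 | (2E,4R)-3-{[dimethyl(propan-2-yloxy)silyl]methyl}-4-hydroxyhepta-2,6-dienoic acid | C=CC[C@@H](O)/C(C[Si](C)(C)OC(C)C)=C\C(=O)O | intermediate
24 | (5R)-4-{[dimethyl(propan-2-yloxy)silyl]methyl}-5-(prop-2-en-1-yl)furan-2(5H)-one | C=CC[C@H]1OC(=O)C=C1C[Si](C)(C)OC(C)C | intermediate
25 | (5R)-4-(hydroxymethyl)-5-(prop-2-en-1-yl)furan-2(5H)-one | C=CC[C@H]1OC(=O)C=C1CO | intermediate
26 | (2E)-4-[(2R)-3-(hydroxymethyl)-5-oxo-2,5-dihydrofuran-2-yl]-2-{2-[(4aS,8aS)-2,5,5,8a-tetramethyl-3,4,4a,5,6,7,8,8a-octahydronaphthalen-1-yl]ethyl}but-2-enal | CC1=C(CC/C(C=O)=C\C[C@H]2OC(=O)C=C2CO)[C@@]2(C)CCCC(C)(C)[C@@H]2CC1 | intermediate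
27 | (5R)-4-(hydroxymethyl)-5-{(2E)-3-(hydroxymethyl)-5-[(4aS,8aS)-2,5,5,8a-tetramethyl-3,4,4a,5,6,7,8,8a-octahydronaphthalen-1-yl]pent-2-en-1-yl}furan-2(5H)-one | CC1=C(CC/C(=C\C[C@H]2OC(=O)C=C2CO)CO)[C@@]2(C)CCCC(C)(C)[C@@H]2CC1 | target

**Step count and risks**

Total steps: 13. Longest linear sequence: 10 (steps 1–8, 12, 13); steps 9–11 form the butenolide branch.

Three steps most likely to fail:

Step 6 (radical ring closure). The tetrasubstituted allenyl sulfone may be too hindered, or may be reduced directly by the metal hydride. The fallback sets out from 9 and comes back at 15. Ethynylmagnesium bromide adds to 9 to give 5-[(1S)-2,2-dimethyl-6-methylidenecyclohexyl]-3-methylpent-1-yn-3-ol F1. PhS(O)Cl/Et3N converts it into 5-[(1S)-2,2-dimethyl-6-methylidenecyclohexyl]-3-methylpent-1-yn-3-yl benzenesulfinate F2, which rearranges on warming to the less hindered, more electrophilic {[5-[(1S)-2,2-dimethyl-6-methylidenecyclohexyl]-3-methylpenta-1,2-dien-1-yl]sulfonyl}benzene F3. The same Fe/PhSiH3 cyclisation gives ({[(4aS,8aS)-2,5,5,8a-tetramethyl-3,4,4a,5,6,7,8,8a-octahydronaphthalen-1-yl]methyl}sulfonyl)benzene F4. The C11–C12 bond is then made in a separate polar step: n-BuLi in THF/DMPU, then 3-bromo-1,1-diethoxypropane, gives 15.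

Step 4 (asymmetric SN2' at a carbon next to a quaternary centre). Attack at the chloromethyl carbon (SN2) or low ee is possible. The fallback sets out from 1 and comes back at 9, and sets C5 by enolate allylation instead. Conjugate addition of MeMgBr (Cu cat.) to 1 and trapping with allyl chloroformate gives 3,3-dimethylcyclohex-1-en-1-yl prop-2-en-1-yl carbonate F5. Pd-catalysed decarboxylative asymmetric allylic alkylation (Trost ligand) gives (2S)-3,3-dimethyl-2-(prop-2-en-1-yl)cyclohexan-1-one F6. Non-basic Lombardo methylenation (Zn, CH2Br2, TiCl4) gives (2S)-1,1-dimethyl-3-methylidene-2-(prop-2-en-1-yl)cyclohexane F7. Aldehyde-selective (nitrite-modified) Wacker oxidation of the monosubstituted alkene gives 3-[(1S)-2,2-dimethyl-6-methylidenecyclohexyl]propanal F8. MeMgBr gives 4-[(1S)-2,2-dimethyl-6-methylidenecyclohexyl]butan-2-ol F9, and Dess–Martin oxidation gives 9.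

Step 7 (desulfonylation). Protonation of the allyl anion at the ring terminus would move the alkene out of the ring. The fallback sets out from 9 and comes back at 16, and avoids sulfur altogether. Addition of 11 to 9 with aqueous work-up gives 1-[(1S)-2,2-dimethyl-6-methylidenecyclohexyl]-8,8-diethoxy-3-methyloct-4-yn-3-ol F10. EtMgCl then Cp2Zr(H)Cl (alkoxide-directed hydrozirconation and β-elimination) gives 8-[(1S)-2,2-dimethyl-6-methylidenecyclohexyl]-1,1-diethoxy-6-methylocta-4,5-diene F11. A reductive MHAT cyclisation (Mn(dpm)3, PhSiH3, t-BuOOH, i-PrOH), in which the allyl radical takes its hydrogen at C11, gives 16 directly.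

Further compounds
F1 | step 6 | 5-[(1S)-2,2-dimethyl-6-methylidenecyclohexyl]-3-methylpent-1-yn-3-ol | C=C1CCCC(C)(C)[C@@H]1CCC(C)(O)C#C
F2 | step 6 | 5-[(1S)-2,2-dimethyl-6-methylidenecyclohexyl]-3-methylpent-1-yn-3-yl benzenesulfinate | C=C1CCCC(C)(C)[C@@H]1CCC(C)(OS(=O)c1ccccc1)C#C
F3 | step 6 | {[5-[(1S)-2,2-dimethyl-6-methylidenecyclohexyl]-3-methylpenta-1,2-dien-1-yl]sulfonyl}benzene | C=C1CCCC(C)(C)[C@@H]1CCC(C)=C=CS(=O)(=O)c1ccccc1
F4 | step 6 | ({[(4aS,8aS)-2,5,5,8a-tetramethyl-3,4,4a,5,6,7,8,8a-octahydronaphthalen-1-yl]methyl}sulfonyl)benzene | CC1=C(CS(=O)(=O)c2ccccc2)[C@@]2(C)CCCC(C)(C)[C@@H]2CC1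
F5 | step 4 | 3,3-dimethylcyclohex-1-en-1-yl prop-2-en-1-yl carbonate | C=CCOC(=O)OC1=CC(C)(C)CCC1
F6 | step 4 | (2S)-3,3-dimethyl-2-(prop-2-en-1-yl)cyclohexan-1-one | O=C1CCCC(C)(C)[C@@H]1CC=C
F7 | step 4 | (2S)-1,1-dimethyl-3-methylidene-2-(prop-2-en-1-yl)cyclohexane | C=C1CCCC(C)(C)[C@@H]1CC=C
F8 | step 4 | 3-[(1S)-2,2-dimethyl-6-methylidenecyclohexyl]propanal | C=C1CCCC(C)(C)[C@@H]1CCC=O
F9 | step 4 | 4-[(1S)-2,2-dimethyl-6-methylidenecyclohexyl]butan-2-ol | C=C1CCCC(C)(C)[C@@H]1CCC(C)O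
F10 | step 7 | 1-[(1S)-2,2-dimethyl-6-methylidenecyclohexyl]-8,8-diethoxy-3-methyloct-4-yn-3-ol | C=C1CCCC(C)(C)[C@@H]1CCC(C)(O)C#CCCC(OCC)OCC
F11 | step 7 | 8-[(1S)-2,2-dimethyl-6-methylidenecyclohexyl]-1,1-diethoxy-6-methylocta-4,5-diene | C=C1CCCC(C)(C)[C@@H]1CCC(C)=C=CCCC(OCC)OCC
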